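**Plan**

1. Locants: ring A is C5 (isopropenyl)–C6 (lactone O)–C7–C8 (acyloxy)–C9–C10 (methyl, vinyl); ring B is the lactone O6–C12(=O)–C11–C7–C6; α is the face of ring A carrying the C10 vinyl group, β the face of the C10 methyl group.
2. Enabling feature: ring B is cis-fused to ring A across C6–C7 (O6 and C11 both α) and the C8 oxygen is β, anti to the C7–C11 bond. This is what a C11 radical tied to O6 by a two-atom acetal tether leaves when it closes 5-exo onto C7 of a C7=C8 alkene and C8 then takes up O2.
3. Retrosynthetic cuts, in order: the C8 ester and C11 acetate C–O bonds; C11–CH3 and C11–O (lactone enolate chemistry); C7–C11 together with C8–O (radical step); C7=C8 (metathesis) and C6–C7 (vinyl addition); C5–C10 (Ireland–Claisen), leaving a Z-allylic 3-methylbut-3-enoate.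
4. Forward: the chain is joined by Stille coupling and esterification, C5–C10 is made by the Claisen step, ring A closes by metathesis, ring B by the radical cyclisation, and the lactone is then hydroxylated, methylated and acylated twice.
5. Stereochemistry: C5 and C10 from a chair Claisen rearrangement of a chiral boron dienolate (absolute sense from the diazaborolidine); C6 from Felkin–Anh hydride delivery; C7 from the O6 tether; C8 from O2 capture on the convex β face; C11 from convex-face methylation of an α-alkoxy enolate.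

Key step: step 10

Assumption: in step 4 the dienolate is taken to form with isopropenyl anti to O–B (as simple esters do with Et3N in non-polar media) and the (S,S)-controller is taken to give the (2R,3S)-acid; if the sense of induction is the reverse, the (R,R)-controller is used and nothing else changes.

**Route**

Step 1
Reactants: 1 but-2-yn-1-ol
Product: 3 (2Z)-3-iodobut-2-en-1-ol, via cyclic alkenylalanate 2 (not isolated)
Conditions: NaAlH2(OCH2CH2OMe)2, THF, 0 °C to rt; then I2, −78 to 0 °C; aq. potassium sodium tartrate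
Reagents that add atoms: iodine (SMILES: II)
Why: Hydroxyl-directed trans-hydroalumination of the propargylic alcohol places aluminium on C3 syn to the CH2O group, and iodinolysis of the C–Al bond with retention should give the Z-iodide.

Step 2
Reactants: 3 (2Z)-3-iodobut-2-en-1-ol; 4 allyltributylstannane
Product: 5 (2Z)-3-methylhexa-2,5-dien-1-ol
Conditions: PdCl2(MeCN)2 (5 mol %), DMF, rt
Reagents that add atoms: none
Why: Stille coupling of an alkenyl iodide with an allylstannane proceeds with retention of alkene geometry and tolerates the free hydroxyl, so the allyl arm should end cis to CH2OH.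

Step 3
Reactants: 5 (2Z)-3-methylhexa-2,5-dien-1-ol; 6 3-methylbut-3-enoic acid
Product: 7 (2Z)-3-methylhexa-2,5-dien-1-yl 3-methylbut-3-enoate
Conditions: DCC, DMAP (5 mol %), CH2Cl2, 0 °C
Reagents that add atoms: none
Why: Steglich esterification of a primary allylic alcohol; low temperature and little DMAP should keep the β,γ-double bond of the acid out of conjugation.

Step 4
Reactants: 7 (2Z)-3-methylhexa-2,5-dien-1-yl 3-methylbut-3-enoate
Product: 10 (2R,3S)-3-ethenyl-3-methyl-2-(prop-1-en-2-yl)hex-5-enoic acid, via boron dienolate 8 (not isolated), via acyloxyborane 9 (not isolated)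
Conditions: (4S,5S)-2-bromo-1,3-bis{[3,5-bis(trifluoromethyl)phenyl]sulfonyl}-4,5-diphenyl-1,3,2-diazaborolidine (1.2 equiv, made in the flask from the (S,S)-bis-sulfonamide and BBr3, CH2Cl2, then evaporation), Et3N, toluene/hexane, −78 °C, then 4 °C; aqueous work-up
Reagents that add atoms: none
Why: Enantioselective boron-enolate Ireland–Claisen rearrangement: the dienolate (isopropenyl anti to O–B) reacts at C5 through a chair in which isopropenyl and the cis-placed allyl arm of the Z-alkene are axial and methyl is equatorial, which puts isopropenyl (C5) and vinyl (C10) on the same face once C6 and C9 are part of ring A, while the C2-symmetric sulfonamide ligand shields one dienolate face and sets the absolute sense.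

Step 5
Reactants: 10 (2R,3S)-3-ethenyl-3-methyl-2-(prop-1-en-2-yl)hex-5-enoic acid
Product: 12 (2R,3S)-3-ethenyl-N-methoxy-N,3-dimethyl-2-(prop-1-en-2-yl)hex-5-enamide, via acid chloride 11 (not isolated)
Conditions: (COCl)2, DMF (cat.), CH2Cl2, 0 °C; evaporate; then MeNH(OMe)·HCl, pyridine, CH2Cl2, −20 to 0 °C
Reagents that add atoms: N,O-dimethylhydroxylamine hydrochloride (SMILES: CNOC.Cl)
Why: Acyl chloride formation and aminolysis (Weinreb amide synthesis); pyridine is too weak a base to turn the acid chloride into a ketene, so C5 should keep its configuration.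

Step 6
Reactants: 12 (2R,3S)-3-ethenyl-N-methoxy-N,3-dimethyl-2-(prop-1-en-2-yl)hex-5-enamide
Product: 14 (4R,5S)-5-ethenyl-5-methyl-4-(prop-1-en-2-yl)octa-1,7-dien-3-one, via magnesium hemiaminal 13 (not isolated)
Conditions: CH2=CHMgBr, THF, −20 to 0 °C; poured into cold aq. HCl
Reagents that add atoms: vinylmagnesium bromide (SMILES: C=C[Mg]Br)
Why: Weinreb ketone synthesis: the chelated tetrahedral adduct survives until the cold acidic quench, which prevents double addition and keeps the liberated amine from adding to the vinyl ketone.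

Step 7
Reactants: 14 (4R,5S)-5-ethenyl-5-methyl-4-(prop-1-en-2-yl)octa-1,7-dien-3-one
Product: 15 (3S,4R,5S)-5-ethenyl-5-methyl-4-(prop-1-en-2-yl)octa-1,7-dien-3-ol
Conditions: NaBH4, CeCl3·7H2O, MeOH, −78 °C
Reagents that add atoms: none
Why: Luche 1,2-reduction under Felkin–Anh control: with quaternary C10 anti to the incoming hydride and isopropenyl gauche to the carbonyl oxygen, hydride passes the C5 hydrogen and should give the 3S carbinol (O6 syn to isopropenyl in the later ring), CeCl3 suppressing conjugate reduction.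

Step 8
Reactants: 15 (3S,4R,5S)-5-ethenyl-5-methyl-4-(prop-1-en-2-yl)octa-1,7-dien-3-ol
Product: 16 (1S,5S,6R)-5-ethenyl-5-methyl-6-(prop-1-en-2-yl)cyclohex-2-en-1-ol
Conditions: RuCl2(=CHPh)(PCy3)2 (first-generation Grubbs catalyst, 5 mol %), CH2Cl2 (0.01 M), 40 °C
Reagents that add atoms: none
Why: Ring-closing metathesis: the first-generation catalyst loads on the unhindered allyl terminus and closes onto the carbinol vinyl group to the six-membered ring A, whereas the 1,1-disubstituted isopropenyl group and the vinyl group on quaternary C10 are too hindered to compete.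

Step 9
Reactants: 16 (1S,5S,6R)-5-ethenyl-5-methyl-6-(prop-1-en-2-yl)cyclohex-2-en-1-ol; 17 ethyl vinyl ether
Product: 18 (3S,4R,5S)-3-(2-bromo-1-ethoxyethoxy)-5-ethenyl-5-methyl-4-(prop-1-en-2-yl)cyclohex-1-ene (both acetal epimers)
Conditions: N-bromosuccinimide, CH2Cl2, −40 to 0 °C
Reagents that add atoms: N-bromosuccinimide (SMILES: O=C1CCC(=O)N1Br)
Why: Bromoacetalisation (haloetherification of an enol ether): bromination of the electron-rich vinyl ether far outruns attack on the isolated alkenes, and O6 captures the oxocarbenium ion to give the mixed acetal, whose acetal configuration is of no consequence.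

Step 10
Reactants: 18 (3S,4R,5S)-3-(2-bromo-1-ethoxyethoxy)-5-ethenyl-5-methyl-4-(prop-1-en-2-yl)cyclohex-1-ene
Product: 20 (3aS,4R,6S,7R,7aR)-2-ethoxy-6-ethenyl-6-methyl-7-(prop-1-en-2-yl)octahydro-1-benzofuran-4-ol (both acetal epimers), via C8 hydroperoxide 19 (not isolated)
Conditions: Bu3SnH (3 equiv, syringe pump), slow stream of dry air, toluene (0.02 M), 0 °C to rt
Reagents that add atoms: dioxygen (SMILES: O=O)
Why: Bu3Sn• abstracts bromine from 18 to give the primary C11 radical, which adds to C7 of the ring alkene, and the resulting secondary C8 radical combines with O2 to a peroxyl radical that Bu3SnH reduces through hydroperoxide 19 to alcohol 20; this is a Ueno–Stork haloacetal cyclisation run as a stannane/air oxygenative radical cyclisation. Ring B (here the 2-ethoxytetrahydrofuran, later the lactone) closes in the 5-exo-trig mode of a 3-oxahex-5-enyl radical, the only mode within reach of the two-atom O6 tether. C7 is set by that tether, which can deliver C11 only to the face of O6 and so gives the cis ring fusion. C8 is set by the bicycle just formed: in the favoured chair O6 and the C10 vinyl group are both axial on the α face and screen it, so O2 should arrive equatorially on the convex β face, anti to the new C7–C11 bond. The step needs ring closure to outrun capture of the C11 radical by O2 or by stannane, which the slow air stream, the slow addition of Bu3SnH and the fast closure of oxygen-containing hexenyl radicals should secure; the isopropenyl and vinyl groups could be reached only through slower six- to eight-membered closures and should stay untouched.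

Step 11
Reactants: 20 cis-fused hydroxy acetal
Product: 21 C8 tert-butyldiphenylsilyl ether of 20
Conditions: t-BuPh2SiCl, imidazole, DMF, rt to 40 °C
Reagents that add atoms: tert-butyl(chloro)diphenylsilane (SMILES: CC(C)(C)[Si](Cl)(c1ccccc1)c1ccccc1)
Why: Silylation of the equatorial secondary alcohol; this silyl ether is chosen because it withstands chromic acid, amide bases and boron Lewis acids.

Step 12
Reactants: 21 C8 silyl ether
Product: 23 cis-fused γ-lactone (C12=O, C11H2, 8β-silyloxy), via lactol 22 (not isolated)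
Conditions: CrO3, H2SO4, H2O/acetone, 0 °C
Reagents that add atoms: water (SMILES: O)
Why: Jones oxidation of the cyclic ethyl acetal: acid hydrolysis to the lactol and chromic acid oxidation should convert both acetal epimers into one γ-lactone, the usual finish of a haloacetal cyclisation, with isolated alkenes and the silyl ether inert.

Step 13
Reactants: 23 γ-lactone
Product: 25 C11 hydroxy lactone (OH on the convex face, cis to H7), via potassium enolate 24 (not isolated)
Conditions: KN(SiMe3)2, THF, −78 °C; then 3-phenyl-2-(phenylsulfonyl)oxaziridine, −78 °C; AcOH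
Reagents that add atoms: 3-phenyl-2-(phenylsulfonyl)oxaziridine (SMILES: O=S(=O)(N1OC1c1ccccc1)c1ccccc1)
Why: Davis enolate hydroxylation: the electrophilic oxygen should enter on the convex face, but the configuration at C11 is immaterial here because this centre is enolised again in step 15.

Step 14
Reactants: 25 C11 hydroxy lactone
Product: 26 C11 methoxymethyl ether
Conditions: MeOCH2Cl, iPr2NEt, CH2Cl2, 0 °C to rt
Reagents that add atoms: chloromethyl methyl ether (SMILES: COCCl)
Why: O-Alkylation to the methoxymethyl ether, which unlike a silyl group cannot migrate to carbon in the enolate of the next step and is stable to LiN(iPr)2.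

Step 15
Reactants: 26 C11 methoxymethyl ether
Product: 28 C11 methyl, C11 methoxymethoxy lactone (11S; methyl cis to H7, O11 cis to C8), via lithium enolate 27 (not isolated)
Conditions: LiN(iPr)2, THF, −78 °C; then MeI, DMPU, −78 to −40 °C
Reagents that add atoms: iodomethane (SMILES: CI)
Why: Alkylation of an α-alkoxy lactone enolate: iodomethane should approach planar C11 from the convex face of the cis-fused bicycle (the side of H6 and H7), away from C8 and its silyloxy group, leaving O11 on the concave face as in the target.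

Step 16
Reactants: 28 C11 methyl, C11 methoxymethoxy lactone
Product: 30 C11 tertiary alcohol, via bromomethyl ether 29 (not isolated)
Conditions: Me2BBr, CH2Cl2, −78 °C; then THF, sat. aq. NaHCO3
Reagents that add atoms: none
Why: Guindon cleavage of a methoxymethyl ether: the boron bromide exchanges methoxide for bromide at the acetal carbon and the bromomethyl ether hydrolyses on work-up, conditions under which silyl ether, lactone and alkenes should survive.

Step 17
Reactants: 30 C11 tertiary alcohol
Product: 31 C11 acetate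
Conditions: Ac2O, DMAP, Et3N, CH2Cl2, rt to 40 °C
Reagents that add atoms: acetic anhydride (SMILES: CC(=O)OC(C)=O)
Why: DMAP-catalysed acetylation, the standard way to esterify a hindered tertiary alcohol; no stereocentre is touched.

Step 18
Reactants: 31 C11 acetate
Product: 32 C8 alcohol (8β-OH, C11 acetoxy lactone)
Conditions: HF·pyridine, pyridine, THF, 0 °C to rt
Reagents that add atoms: none
Why: Fluoride-induced desilylation under buffered acidic conditions frees O8 without generating an alkoxide, which should avoid migration of the neighbouring tertiary acetate to O8.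

Step 19
Reactants: 32 C8 alcohol; 6 3-methylbut-3-enoic acid
Product: 33 (3S,3aS,4R,6S,7R,7aR)-3-(acetyloxy)-6-ethenyl-3,6-dimethyl-2-oxo-7-(prop-1-en-2-yl)octahydro-1-benzofuran-4-yl 3-methylbut-3-enoate (CNP0106639.1)
Conditions: DCC, DMAP (10 mol %), CH2Cl2, −20 to 0 °C
Reagents that add atoms: none
Why: Steglich esterification of the secondary C8 alcohol with retention at C8; low temperature and catalytic DMAP should keep the β,γ-unsaturated acyl group from isomerising to the conjugated 3-methylbut-2-enoate.

**Compound list**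

1 | but-2-yn-1-ol | CC#CCO | starting material
2 | sodium cyclic alkenylalanate (five-membered O–Al–C3=C2–C1 ring, two 2-methoxyethoxy ligands on Al) | [Na+].CC1=CCO[Al-]1(OCCOC)OCCOC | intermediate
3 | (2Z)-3-iodobut-2-en-1-ol | C/C(I)=C/CO | intermediate
4 | allyltributylstannane | C=CC[Sn](CCCC)(CCCC)CCCC | starting material
5 | (2Z)-3-methylhexa-2,5-dien-1-ol (allyl arm cis to CH2OH) | C=CC/C(C)=C\CO | intermediate
6 | 3-methylbut-3-enoic acid | C=C(C)CC(=O)O | starting material
7 | (2Z)-3-methylhexa-2,5-dien-1-yl 3-methylbut-3-enoate | C=C(C)CC(=O)OC/C=C(/C)CC=C | intermediate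
8 | boron dienolate of 7 on the (4S,5S)-diazaborolidine (isopropenyl anti to O–B) | C=C(C)/C=C(/OB1N(S(=O)(=O)c2cc(cc(c2)C(F)(F)F)C(F)(F)F)[C@@H](c2ccccc2)[C@H](c2ccccc2)N1S(=O)(=O)c1cc(cc(c1)C(F)(F)F)C(F)(F)F)OC/C=C(/C)CC=C | intermediate
9 | acyloxyborane of acid 10 on the (4S,5S)-diazaborolidine | O=C(OB1N(S(=O)(=O)c2cc(cc(c2)C(F)(F)F)C(F)(F)F)[C@@H](c2ccccc2)[C@H](c2ccccc2)N1S(=O)(=O)c1cc(cc(c1)C(F)(F)F)C(F)(F)F)[C@H](C(C)=C)[C@](C)(C=C)CC=C | intermediate
10 | (2R,3S)-3-ethenyl-3-methyl-2-(prop-1-en-2-yl)hex-5-enoic acid | OC(=O)[C@H](C(C)=C)[C@](C)(C=C)CC=C | intermediate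
11 | (2R,3S)-3-ethenyl-3-methyl-2-(prop-1-en-2-yl)hex-5-enoyl chloride | ClC(=O)[C@H](C(C)=C)[C@](C)(C=C)CC=C | intermediate
12 | (2R,3S)-3-ethenyl-N-methoxy-N,3-dimethyl-2-(prop-1-en-2-yl)hex-5-enamide | CON(C)C(=O)[C@H](C(C)=C)[C@](C)(C=C)CC=C | intermediate
13 | bromomagnesium hemiaminal from vinyl addition to 12 (new carbinol carbon unassigned) | C=CC(O[Mg]Br)(N(C)OC)[C@H](C(C)=C)[C@](C)(C=C)CC=C | intermediate
14 | (4R,5S)-5-ethenyl-5-methyl-4-(prop-1-en-2-yl)octa-1,7-dien-3-one | C=CC(=O)[C@H](C(C)=C)[C@](C)(C=C)CC=C | intermediate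
15 | (3S,4R,5S)-5-ethenyl-5-methyl-4-(prop-1-en-2-yl)octa-1,7-dien-3-ol | C=C[C@H](O)[C@H](C(C)=C)[C@](C)(C=C)CC=C | intermediate
16 | (1S,5S,6R)-5-ethenyl-5-methyl-6-(prop-1-en-2-yl)cyclohex-2-en-1-ol (OH, isopropenyl and vinyl all α) | C=C[C@]1(C)CC=C[C@H](O)[C@@H]1C(=C)C | intermediate
17 | ethyl vinyl ether | C=COCC | starting material
18 | (3S,4R,5S)-3-(2-bromo-1-ethoxyethoxy)-5-ethenyl-5-methyl-4-(prop-1-en-2-yl)cyclohex-1-ene (O6 bromoacetal of 16, both acetal epimers) | C=C[C@]1(C)CC=C[C@H](OC(OCC)CBr)[C@@H]1C(=C)C | intermediate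
19 | cis-fused bicyclic ethyl acetal with 8β-hydroperoxy group (both acetal epimers) | C=C[C@]1(C)C[C@@H](OO)[C@H]2[C@H](OC(OCC)C2)[C@@H]1C(=C)C | intermediate
20 | (3aS,4R,6S,7R,7aR)-2-ethoxy-6-ethenyl-6-methyl-7-(prop-1-en-2-yl)octahydro-1-benzofuran-4-ol (cis-fused, 8β-OH, both acetal epimers) | C=C[C@]1(C)C[C@@H](O)[C@H]2[C@H](OC(OCC)C2)[C@@H]1C(=C)C | intermediate
21 | 8-O-tert-butyldiphenylsilyl ether of 20 | C=C[C@]1(C)C[C@@H](O[Si](c3ccccc3)(c3ccccc3)C(C)(C)C)[C@H]2[C@H](OC(OCC)C2)[C@@H]1C(=C)C | intermediate
22 | lactol (OEt of 21 replaced by OH, both epimers) | C=C[C@]1(C)C[C@@H](O[Si](c3ccccc3)(c3ccccc3)C(C)(C)C)[C@H]2[C@H](OC(O)C2)[C@@H]1C(=C)C | intermediate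
23 | cis-fused γ-lactone, C11H2, 8β-silyloxy | C=C[C@]1(C)C[C@@H](O[Si](c3ccccc3)(c3ccccc3)C(C)(C)C)[C@H]2[C@H](OC(=O)C2)[C@@H]1C(=C)C | intermediate
24 | potassium enolate of 23 | C=C[C@]1(C)C[C@@H](O[Si](c3ccccc3)(c3ccccc3)C(C)(C)C)[C@H]2[C@H](OC([O-])=C2)[C@@H]1C(=C)C.[K+] | intermediate
25 | C11 hydroxy lactone (OH cis to H7) | C=C[C@]1(C)C[C@@H](O[Si](c3ccccc3)(c3ccccc3)C(C)(C)C)[C@H]2[C@H](OC(=O)[C@@H]2O)[C@@H]1C(=C)C | intermediate
26 | C11 methoxymethyl ether of 25 | C=C[C@]1(C)C[C@@H](O[Si](c3ccccc3)(c3ccccc3)C(C)(C)C)[C@H]2[C@H](OC(=O)[C@@H]2OCOC)[C@@H]1C(=C)C | intermediate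
27 | lithium enolate of 26 | C=C[C@]1(C)C[C@@H](O[Si](c3ccccc3)(c3ccccc3)C(C)(C)C)[C@H]2[C@H](OC([O-])=C2OCOC)[C@@H]1C(=C)C.[Li+] | intermediate
28 | 11S lactone with C11 methyl (cis to H7) and C11 methoxymethoxy (cis to C8) | C=C[C@]1(C)C[C@@H](O[Si](c3ccccc3)(c3ccccc3)C(C)(C)C)[C@H]2[C@H](OC(=O)[C@@]2(C)OCOC)[C@@H]1C(=C)C | intermediate
29 | C11 bromomethyl ether | C=C[C@]1(C)C[C@@H](O[Si](c3ccccc3)(c3ccccc3)C(C)(C)C)[C@H]2[C@H](OC(=O)[C@@]2(C)OCBr)[C@@H]1C(=C)C | intermediate
30 | C11 tertiary alcohol (11-hydroxy-11-methyl lactone, 8β-silyloxy) | C=C[C@]1(C)C[C@@H](O[Si](c3ccccc3)(c3ccccc3)C(C)(C)C)[C@H]2[C@H](OC(=O)[C@@]2(C)O)[C@@H]1C(=C)C | intermediate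
31 | C11 acetate of 30 | C=C[C@]1(C)C[C@@H](O[Si](c3ccccc3)(c3ccccc3)C(C)(C)C)[C@H]2[C@H](OC(=O)[C@@]2(C)OC(C)=O)[C@@H]1C(=C)C | intermediate
32 | 8β-hydroxy C11 acetoxy lactone | C=C[C@]1(C)C[C@@H](O)[C@H]2[C@H](OC(=O)[C@@]2(C)OC(C)=O)[C@@H]1C(=C)C | intermediate
33 | (3S,3aS,4R,6S,7R,7aR)-3-(acetyloxy)-6-ethenyl-3,6-dimethyl-2-oxo-7-(prop-1-en-2-yl)octahydro-1-benzofuran-4-yl 3-methylbut-3-enoate | C=C[C@]1(C)C[C@@H](OC(=O)CC(=C)C)[C@H]2[C@H](OC(=O)[C@@]2(C)OC(C)=O)[C@@H]1C(=C)C | target

**Count**

Total: 19 steps. Longest linear sequence: 19 steps, from but-2-yn-1-ol 1.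

**Steps most likely to fail**

Step 4. The dienolate may form with isopropenyl syn to O–B, or the axial allyl arm of the Z-alkene may loosen the chair, so that the C10 epimer or material of low enantiomeric purity results. The fallback changes the alkene geometry instead of relying on the enolate geometry. It sets out from acid 6: zirconium-catalysed carboalumination of commercial pent-1-en-4-yne (AlMe3, Cp2ZrCl2, then paraformaldehyde) gives (2E)-3-methylhexa-2,5-dien-1-ol F1, and Steglich esterification with 6 gives (2E)-3-methylhexa-2,5-dien-1-yl 3-methylbut-3-enoate F2. Boron Ireland–Claisen rearrangement of F2 through the dienolate with isopropenyl syn to O–B (iPr2NEt, CH2Cl2), now with allyl and isopropenyl both equatorial in the chair, gives the same relative configuration; because the face of C5 shown to the allyl unit is reversed with the enolate geometry, the antipodal (R,R)-controller is used. The sequence comes back to the route at acid 10.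

Step 10. Capture of the C8 radical by oxygen may lack facial selectivity, so that attack on the screened α face gives the C8 epimer alongside 20 (too fast an air stream would in addition oxygenate the C11 radical before ring closure). The fallback corrects the configuration by substitution instead of by radical capture. It sets out from bromoacetal 18: the 8α-hydroxy epimer F3 formed in the cyclisation is separated and treated with 4-nitrobenzoic acid, PPh3 and diisopropyl azodicarboxylate (Mitsunobu inversion) to give the 8β 4-nitrobenzoate F4, and methanolysis (K2CO3, MeOH) comes back to the route at alcohol 20.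

Step 6. The Grignard reagent may deprotonate C5, which is α to the amide and allylic, instead of adding to the hindered amide, with recovery of material or migration of the isopropenyl double bond into conjugation. The fallback reaches the ketone through the aldehyde oxidation level, where addition is fast. It sets out from acid 10: reduction (LiAlH4, Et2O) gives (2R,3S)-3-ethenyl-3-methyl-2-(prop-1-en-2-yl)hex-5-en-1-ol F5, Dess–Martin oxidation gives (2R,3S)-3-ethenyl-3-methyl-2-(prop-1-en-2-yl)hex-5-enal F6, addition of CH2=CHMgBr at −78 °C gives (4R,5S)-5-ethenyl-5-methyl-4-(prop-1-en-2-yl)octa-1,7-dien-3-ol as both C3 epimers F7, and a second Dess–Martin oxidation comes back to the route at ketone 14.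

**Further compounds**

F1 | step 4 | (2E)-3-methylhexa-2,5-dien-1-ol | C=CC/C(C)=C/CO
F2 | step 4 | (2E)-3-methylhexa-2,5-dien-1-yl 3-methylbut-3-enoate | C=C(C)CC(=O)OC/C=C(\C)CC=C
F3 | step 10 | C8 epimer of 20 (8α-hydroxy, both acetal epimers) | C=C[C@]1(C)C[C@H](O)[C@H]2[C@H](OC(OCC)C2)[C@@H]1C(=C)C
F4 | step 10 | 8β 4-nitrobenzoate of 20 | C=C[C@]1(C)C[C@@H](OC(=O)c3ccc(cc3)[N+](=O)[O-])[C@H]2[C@H](OC(OCC)C2)[C@@H]1C(=C)C
F5 | step 6 | (2R,3S)-3-ethenyl-3-methyl-2-(prop-1-en-2-yl)hex-5-en-1-ol | OC[C@H](C(C)=C)[C@](C)(C=C)CC=C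
F6 | step 6 | (2R,3S)-3-ethenyl-3-methyl-2-(prop-1-en-2-yl)hex-5-enal | O=C[C@H](C(C)=C)[C@](C)(C=C)CC=C
F7 | step 6 | (4R,5S)-5-ethenyl-5-methyl-4-(prop-1-en-2-yl)octa-1,7-dien-3-ol, both C3 epimers | C=CC(O)[C@H](C(C)=C)[C@](C)(C=C)CC=C
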